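The oxolane ring (O1, C2–C5) of the target carries the aroyl carbon C7' on C4 and, on the neighbouring C3, both the benzylic ring carbon C2 and the hydroxymethyl carbon C9. This vicinal pattern is read as a butenolide: β-carbon = C4, α-carbon = C3, lactone carbonyl = C9, acetal carbon = C5. One operation then adds a syringyl acyl-anion equivalent (lithiated dithiane) to C4 and a protected vanillin to C3 of (5R)-5-(l-menthyloxy)-2(5H)-furanone, forming C4–C7' and C2–C3 and fixing C3 by relay from the acetal centre. Reduction, benzylic cycloetherification (O1–C2), carbonyl release, C4 epimerisation and debenzylation complete the route.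

Key step: step 5

Remark: 4-benzyloxy-3-methoxybenzaldehyde is a catalogue aldehyde and is used as bought; the carbinol centre made in the key step is carried as both epimers because the later ring closure passes through a planar benzylic cation.

Step 1
Reactants: 1 furfural
Product: 3 5-hydroxy-2(5H)-furanone, via furfural endoperoxide 2 (not isolated)
Conditions: O2, hν (visible), rose bengal (cat.), MeOH, rt
Reagents that add atoms: oxygen, O=O
Why: Sensitised photooxygenation, i.e. [4+2] addition of singlet oxygen across the furan and methanol-assisted loss of the formyl carbon as methyl formate, is the standard entry to this hydroxybutenolide; the lactol centre is labile and is not controlled.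

Step 2
Reactants: 3 5-hydroxy-2(5H)-furanone; 4 l-menthol
Product: 6 (5R)-5-(l-menthyloxy)-2(5H)-furanone, via (5S) acetal epimer 5 (not isolated)
Conditions: CSA (cat.), toluene, reflux, azeotropic removal of water; crystallisation from petroleum ether, liquors re-equilibrated with CSA and recrystallised
Reagents that add atoms: none
Why: Acid-catalysed acetalisation of the lactol with the chiral alcohol gives both C5 epimers, which interconvert under the acid, and since the (5R) epimer is the crystalline one the acetal stereocentre is set by crystallisation-driven equilibration.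

Step 3
Reactants: 7 syringaldehyde
Product: 8 4-benzyloxy-3,5-dimethoxybenzaldehyde
Conditions: BnBr, K2CO3, DMF, rt
Reagents that add atoms: benzyl bromide, BrCc1ccccc1
Why: Williamson etherification of the acidic phenol; the benzyl ether is chosen because it should survive butyllithium, LiAlH4, acid, divalent mercury and DBU and leave under neutral conditions at the end.

Step 4
Reactants: 8 4-benzyloxy-3,5-dimethoxybenzaldehyde
Product: 9 2-(4-benzyloxy-3,5-dimethoxyphenyl)-1,3-dithiane
Conditions: HS(CH2)3SH, BF3·OEt2 (cat.), CH2Cl2, 0 °C → rt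
Reagents that add atoms: propane-1,3-dithiol, SCCCS
Why: Lewis-acid-catalysed dithioacetalisation of an aromatic aldehyde turns the future C7' into an acyl-anion equivalent (umpolung).

Step 5
Reactants: 9 2-(4-benzyloxy-3,5-dimethoxyphenyl)-1,3-dithiane; 6 (5R)-5-(l-menthyloxy)-2(5H)-furanone; 10 4-benzyloxy-3-methoxybenzaldehyde
Product: 14 (3S,4R,5R)-3-[(4-benzyloxy-3-methoxyphenyl)(hydroxy)methyl]-4-[2-(4-benzyloxy-3,5-dimethoxyphenyl)-1,3-dithian-2-yl]-5-(l-menthyloxy)dihydrofuran-2(3H)-one (both carbinol epimers), via lithiated dithiane 11 (not isolated), via lactone lithium enolate 12 (not isolated), via lithium aldolate 13 (not isolated)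
Conditions: n-BuLi, THF, −78 → −20 °C; 6, −78 °C; 10, −78 °C; AcOH, −78 °C
Reagents that add atoms: none
Why: Butyllithium removes the acidic C–H between the two sulfur atoms of 9, and the soft, aryl- and sulfur-stabilised carbanion 11 adds in conjugate fashion to C4 of 6 on the face opposite the C5 menthyloxy group, creating C4–C7' and the enolate 12. The enolate then adds to the non-enolisable aldehyde 10 on the face opposite the bulky dithianyl group, creating C2–C3 with the C3 and C4 substituents trans, and the aldolate 13 is protonated cold with acetic acid before retro-aldol cleavage can set in. The closest known reaction type is the tandem Michael addition–aldol reaction (conjugate addition with enolate trapping) of lithiated 2-aryl-1,3-dithianes with 5-alkoxy-2(5H)-furanones and aromatic aldehydes. No ring is closed. C4 is controlled by the acetal stereocentre C5 (substrate control, anti addition) and C3 by the new C4 centre (anti approach of the aldehyde), while the carbinol centre C2 is left uncontrolled on purpose. The step needs 1,4- over 1,2-addition and C–C bond formation over proton transfer, which the delocalised dithianyl anion, the unhindered β-carbon, the absence of acidic protons in 10 and the low temperature should secure.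

Step 6
Reactants: 14 aldol adduct (both carbinol epimers)
Product: 15 (2R,3R)-2-[(4-benzyloxy-3-methoxyphenyl)(hydroxy)methyl]-3-[2-(4-benzyloxy-3,5-dimethoxyphenyl)-1,3-dithian-2-yl]butane-1,4-diol (both carbinol epimers)
Conditions: LiAlH4, THF, 0 °C → rt; H2O then aq. NaOH; menthol removed by chromatography
Reagents that add atoms: none
Why: Hydride reduces the lactone carbonyl (C9) to a primary alcohol and reductively opens the acetal carbon (C5) to the second primary alcohol with release of menthol, while the dithiane, the benzyl ethers and the C3 and C4 centres are untouched (LiAlH4 reduction of a γ-alkoxybutyrolactone to a 1,4-diol).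

Step 7
Reactants: 15 triol (both carbinol epimers)
Product: 17 [(2S,3R,4R)-2-(4-benzyloxy-3-methoxyphenyl)-4-[2-(4-benzyloxy-3,5-dimethoxyphenyl)-1,3-dithian-2-yl]oxolan-3-yl]methanol, via benzylic cation 16 (not isolated)
Conditions: CSA (cat.), CH2Cl2, 0 °C → rt
Reagents that add atoms: none
Why: The acid ionises only the p-alkoxybenzylic C2–OH, both carbinol epimers give the same cation 16, and the C5 hydroxyl closes O1–C2 through a five-membered transition state (the C9 hydroxyl could only form an oxetane) with the aryl group settling anti to the C3 hydroxymethyl and C4 dithianyl groups, so C2 is set (2S) by C3 in a reversible SN1 cycloetherification of a benzylic 1,4-diol.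

Step 8
Reactants: 17 oxolane dithiane
Product: 18 (2S,3R,4R)-4-(4-benzyloxy-3,5-dimethoxybenzoyl)-2-(4-benzyloxy-3-methoxyphenyl)-3-(hydroxymethyl)oxolane (3,4-cis ketone)
Conditions: Hg(ClO4)2·3H2O, CaCO3, THF–H2O, 0 °C → rt
Reagents that add atoms: water, O
Why: Thiophilic divalent mercury cleaves both C–S bonds and water delivers the carbonyl oxygen (metal-assisted dithioacetal hydrolysis), the carbonate buffer protecting the acid-labile benzylic ring ether; any partial scrambling of C4 here is immaterial before step 9.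

Step 9
Reactants: 18 3,4-cis ketone
Product: 19 (2S,3R,4S)-4-(4-benzyloxy-3,5-dimethoxybenzoyl)-2-(4-benzyloxy-3-methoxyphenyl)-3-(hydroxymethyl)oxolane (all-trans ketone)
Conditions: DBU, CH2Cl2, rt
Reagents that add atoms: none
Why: DBU reversibly enolises the only acidic C–H (C4–H next to the aryl ketone) and reprotonation should give the thermodynamically preferred all-trans ring (base-mediated α-epimerisation of a ketone), ring opening by β-alkoxide loss being disfavoured because the C5–O1 bond lies close to the nodal plane of the exocyclic enolate; C4 is thus set (4S) by C3 under thermodynamic control.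

Step 10
Reactants: 19 all-trans ketone
Product: 20 (2S,3R,4S)-4-(4-hydroxy-3,5-dimethoxybenzoyl)-2-(4-hydroxy-3-methoxyphenyl)-3-(hydroxymethyl)oxolane (CNP0169680.1)
Conditions: H2 (1 atm), 10% Pd/C, EtOAc, rt, stopped after two equivalents of H2
Reagents that add atoms: none
Why: Hydrogenolysis of the two aryl benzyl ethers over palladium on carbon in a neutral aprotic solvent is faster than cleavage of the cyclic benzylic C2–O1 ether or reduction of the electron-rich aryl ketone, so the diphenol should form with no stereocentre touched.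

Compound list
1 | furfural (furan-2-carbaldehyde) | O=Cc1ccco1 | starting material
2 | furfural 2,5-endoperoxide (2,3,7-trioxabicyclo[2.2.1]hept-5-ene-1-carbaldehyde) | O=CC12OOC(C=C1)O2 | intermediate (not isolated)
3 | 5-hydroxy-2(5H)-furanone, racemic lactol | O=C1C=CC(O)O1 | intermediate
4 | l-menthol, (1R,2S,5R)-2-isopropyl-5-methylcyclohexan-1-ol | O[C@@H]1C[C@H](C)CC[C@H]1C(C)C | starting material
5 | (5S)-5-(l-menthyloxy)-2(5H)-furanone | O=C1C=C[C@@H](O[C@@H]2C[C@H](C)CC[C@H]2C(C)C)O1 | intermediate (not isolated)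
6 | (5R)-5-(l-menthyloxy)-2(5H)-furanone | O=C1C=C[C@H](O[C@@H]2C[C@H](C)CC[C@H]2C(C)C)O1 | intermediate
7 | syringaldehyde (4-hydroxy-3,5-dimethoxybenzaldehyde) | COc1cc(C=O)cc(OC)c1O | starting material
8 | 4-benzyloxy-3,5-dimethoxybenzaldehyde | COc1cc(C=O)cc(OC)c1OCc1ccccc1 | intermediate
9 | 2-(4-benzyloxy-3,5-dimethoxyphenyl)-1,3-dithiane | COc1cc(C2SCCCS2)cc(OC)c1OCc1ccccc1 | intermediate
10 | 4-benzyloxy-3-methoxybenzaldehyde | COc1cc(C=O)ccc1OCc1ccccc1 | starting material
11 | 2-lithio-2-(4-benzyloxy-3,5-dimethoxyphenyl)-1,3-dithiane | COc1cc(C2([Li])SCCCS2)cc(OC)c1OCc1ccccc1 | intermediate (not isolated)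
12 | lithium enolate of (4R,5R)-4-[2-(4-benzyloxy-3,5-dimethoxyphenyl)-1,3-dithian-2-yl]-5-(l-menthyloxy)dihydrofuran-2(3H)-one | [Li]OC1=C[C@@H](C2(c3cc(OC)c(OCc4ccccc4)c(OC)c3)SCCCS2)[C@H](O[C@@H]2C[C@H](C)CC[C@H]2C(C)C)O1 | intermediate (not isolated)
13 | lithium aldolate of 14 (both carbinol epimers) | O=C1O[C@@H](O[C@@H]2C[C@H](C)CC[C@H]2C(C)C)[C@H](C2(c3cc(OC)c(OCc4ccccc4)c(OC)c3)SCCCS2)[C@H]1C(O[Li])c1ccc(OCc2ccccc2)c(OC)c1 | intermediate (not isolated)
14 | (3S,4R,5R)-3-[(4-benzyloxy-3-methoxyphenyl)(hydroxy)methyl]-4-[2-(4-benzyloxy-3,5-dimethoxyphenyl)-1,3-dithian-2-yl]-5-(l-menthyloxy)dihydrofuran-2(3H)-one, both carbinol epimers | O=C1O[C@@H](O[C@@H]2C[C@H](C)CC[C@H]2C(C)C)[C@H](C2(c3cc(OC)c(OCc4ccccc4)c(OC)c3)SCCCS2)[C@H]1C(O)c1ccc(OCc2ccccc2)c(OC)c1 | intermediate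
15 | (2R,3R)-2-[(4-benzyloxy-3-methoxyphenyl)(hydroxy)methyl]-3-[2-(4-benzyloxy-3,5-dimethoxyphenyl)-1,3-dithian-2-yl]butane-1,4-diol, both carbinol epimers | OC[C@H](C(O)c1ccc(OCc2ccccc2)c(OC)c1)[C@H](CO)C1(c2cc(OC)c(OCc3ccccc3)c(OC)c2)SCCCS1 | intermediate
16 | benzylic (C2) cation derived from 15 | OC[C@H]([CH+]c1ccc(OCc2ccccc2)c(OC)c1)[C@H](CO)C1(c2cc(OC)c(OCc3ccccc3)c(OC)c2)SCCCS1 | intermediate (not isolated)
17 | [(2S,3R,4R)-2-(4-benzyloxy-3-methoxyphenyl)-4-[2-(4-benzyloxy-3,5-dimethoxyphenyl)-1,3-dithian-2-yl]oxolan-3-yl]methanol (2,3-trans, 3,4-cis) | COc1cc([C@H]2OC[C@H](C3(c4cc(OC)c(OCc5ccccc5)c(OC)c4)SCCCS3)[C@@H]2CO)ccc1OCc1ccccc1 | intermediate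
18 | (2S,3R,4R)-4-(4-benzyloxy-3,5-dimethoxybenzoyl)-2-(4-benzyloxy-3-methoxyphenyl)-3-(hydroxymethyl)oxolane (2,3-trans, 3,4-cis) | COc1cc([C@H]2OC[C@H](C(=O)c3cc(OC)c(OCc4ccccc4)c(OC)c3)[C@@H]2CO)ccc1OCc1ccccc1 | intermediate
19 | (2S,3R,4S)-4-(4-benzyloxy-3,5-dimethoxybenzoyl)-2-(4-benzyloxy-3-methoxyphenyl)-3-(hydroxymethyl)oxolane (all-trans) | COc1cc([C@H]2OC[C@@H](C(=O)c3cc(OC)c(OCc4ccccc4)c(OC)c3)[C@@H]2CO)ccc1OCc1ccccc1 | intermediate
20 | (2S,3R,4S)-4-(4-hydroxy-3,5-dimethoxybenzoyl)-2-(4-hydroxy-3-methoxyphenyl)-3-(hydroxymethyl)oxolane, CNP0169680.1 | COc1cc([C@H]2OC[C@@H](C(=O)c3cc(OC)c(O)c(OC)c3)[C@@H]2CO)ccc1O | target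

Total step count: 10.
Longest linear sequence: 8 steps (steps 1, 2, 5, 6, 7, 8, 9, 10 from furfural; equally steps 3 to 10 from syringaldehyde).

Steps most likely to fail

Step 5. The dithianyl anion may act as a base towards the butenolide instead of adding to it. The enolate may add to a second molecule of butenolide before the aldehyde arrives. The aldol addition may also revert on warming. In the fallback the two C–C bonds are made in separate operations. Setting out from 6 and 11, the enolate 12 is protonated (NH4Cl, −78 °C) and the conjugate adduct (4R,5R)-4-[2-(4-benzyloxy-3,5-dimethoxyphenyl)-1,3-dithian-2-yl]-5-(l-menthyloxy)dihydrofuran-2(3H)-one F1 is isolated and purified. It is re-enolised with LDA (THF, −78 °C) and transmetalated with ZnCl2 to the chlorozinc enolate F2, whose chelated zinc aldolate should not revert. Addition of 10 and aqueous NH4Cl work-up then return to the route at 14.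

Step 7. The benzylic cation may be intercepted by the electron-rich dimethoxyaryl ring on C7' (six-membered carbocyclisation) or by sulfur, or may lose the C3 proton. Equilibration to the 2,3-trans ring may also stay incomplete. In the fallback the ring is closed through a neutral p-quinone methide, which needs the guaiacyl oxygen free. Setting out from enolate 12 (made as in step 5), the aldehyde partner is replaced by 4-formyl-2-methoxyphenyl pivalate F3 (from vanillin, PivCl, Et3N, CH2Cl2). This gives the pivalate aldol adduct F4. LiAlH4 (THF, 0 °C → rt) reduces lactone and acetal and removes the pivaloyl group in the same operation, giving the phenolic triol (2R,3R)-3-[2-(4-benzyloxy-3,5-dimethoxyphenyl)-1,3-dithian-2-yl]-2-[hydroxy(4-hydroxy-3-methoxyphenyl)methyl]butane-1,4-diol F5. With PPTS (cat.) in CH2Cl2 at rt only the p-hydroxybenzylic alcohol should ionise. Reversible 5-exo addition of the C5 hydroxyl should then give the trans phenol [(2S,3R,4R)-4-[2-(4-benzyloxy-3,5-dimethoxyphenyl)-1,3-dithian-2-yl]-2-(4-hydroxy-3-methoxyphenyl)oxolan-3-yl]methanol F6 under conditions too mild for arene alkylation. Selective phenol benzylation (BnBr, K2CO3, acetone) returns to the route at 17.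

Step 9. Ring–chain tautomerism of the cis ketol, in which the C9 hydroxyl adds to the C7' carbonyl to form a cis-fused bicyclic hemiketal, may withhold the ketone from enolisation or hold C4 in the cis configuration. In the fallback the hydroxyl is masked before the carbonyl is released. Setting out from 17, acetylation (Ac2O, pyridine, DMAP) gives the acetate of 17 F7. Dithiane hydrolysis as in step 8 gives the 3,4-cis keto acetate F8. DBU (CH2Cl2, rt) then epimerises C4 with no hemiketal available, giving the all-trans keto acetate F9. K2CO3 in MeOH at 0 °C removes the acetate and returns to the route at 19; the trans ketol could form a hemiketal only through a strained trans ring fusion.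

Further compounds
F1 | step 5 | (4R,5R)-4-[2-(4-benzyloxy-3,5-dimethoxyphenyl)-1,3-dithian-2-yl]-5-(l-menthyloxy)dihydrofuran-2(3H)-one | O=C1C[C@@H](C2(c3cc(OC)c(OCc4ccccc4)c(OC)c3)SCCCS2)[C@H](O[C@@H]2C[C@H](C)CC[C@H]2C(C)C)O1
F2 | step 5 | chlorozinc enolate of F1 | Cl[Zn]OC1=C[C@@H](C2(c3cc(OC)c(OCc4ccccc4)c(OC)c3)SCCCS2)[C@H](O[C@@H]2C[C@H](C)CC[C@H]2C(C)C)O1
F3 | step 7 | 4-formyl-2-methoxyphenyl pivalate | COc1cc(C=O)ccc1OC(=O)C(C)(C)C
F4 | step 7 | (3S,4R,5R)-4-[2-(4-benzyloxy-3,5-dimethoxyphenyl)-1,3-dithian-2-yl]-3-[hydroxy(3-methoxy-4-pivaloyloxyphenyl)methyl]-5-(l-menthyloxy)dihydrofuran-2(3H)-one, both carbinol epimers | O=C1O[C@@H](O[C@@H]2C[C@H](C)CC[C@H]2C(C)C)[C@H](C2(c3cc(OC)c(OCc4ccccc4)c(OC)c3)SCCCS2)[C@H]1C(O)c1ccc(OC(=O)C(C)(C)C)c(OC)c1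
F5 | step 7 | (2R,3R)-3-[2-(4-benzyloxy-3,5-dimethoxyphenyl)-1,3-dithian-2-yl]-2-[hydroxy(4-hydroxy-3-methoxyphenyl)methyl]butane-1,4-diol, both carbinol epimers | OC[C@H](C(O)c1ccc(O)c(OC)c1)[C@H](CO)C1(c2cc(OC)c(OCc3ccccc3)c(OC)c2)SCCCS1
F6 | step 7 | [(2S,3R,4R)-4-[2-(4-benzyloxy-3,5-dimethoxyphenyl)-1,3-dithian-2-yl]-2-(4-hydroxy-3-methoxyphenyl)oxolan-3-yl]methanol | COc1cc([C@H]2OC[C@H](C3(c4cc(OC)c(OCc5ccccc5)c(OC)c4)SCCCS3)[C@@H]2CO)ccc1O
F7 | step 9 | [(2S,3R,4R)-2-(4-benzyloxy-3-methoxyphenyl)-4-[2-(4-benzyloxy-3,5-dimethoxyphenyl)-1,3-dithian-2-yl]oxolan-3-yl]methyl acetate | COc1cc([C@H]2OC[C@H](C3(c4cc(OC)c(OCc5ccccc5)c(OC)c4)SCCCS3)[C@@H]2COC(C)=O)ccc1OCc1ccccc1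
F8 | step 9 | [(2S,3R,4R)-4-(4-benzyloxy-3,5-dimethoxybenzoyl)-2-(4-benzyloxy-3-methoxyphenyl)oxolan-3-yl]methyl acetate (3,4-cis) | COc1cc([C@H]2OC[C@H](C(=O)c3cc(OC)c(OCc4ccccc4)c(OC)c3)[C@@H]2COC(C)=O)ccc1OCc1ccccc1
F9 | step 9 | [(2S,3R,4S)-4-(4-benzyloxy-3,5-dimethoxybenzoyl)-2-(4-benzyloxy-3-methoxyphenyl)oxolan-3-yl]methyl acetate (all-trans) | COc1cc([C@H]2OC[C@@H](C(=O)c3cc(OC)c(OCc4ccccc4)c(OC)c3)[C@@H]2COC(C)=O)ccc1OCc1ccccc1
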